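**Assumption:** the target SMILES has no stereocentre (the molecule is achiral), so there is no enantiomer to select; the route makes this one constitution, 4,6-bis(4-hydroxybenzyl)-5-(2-phenylethyl)benzene-1,3-diol.

**Retrosynthetic overview**
1. Target ⇒ move both 4-hydroxybenzyl groups from carbon back onto the neighbouring resorcinol oxygens (reverse 1,3 O→C shift): the bis(4-silyloxybenzyl) ether of the 5-phenethylresorcinol core.
2. Key disconnection: both resorcinol C(aryl)–O bonds of that bis-ether ⇒ 1,3-dichloro-5-(2-phenylethyl)benzene + two [4-(triisopropylsilyloxy)phenyl]methanol, joined by a double Pd-catalysed C–O coupling. The benzylic oxygen of each alcohol ends as a phenolic oxygen of the target.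
3. The dichloride ⇒ 1-bromo-3,5-dichlorobenzene + phenethylmagnesium chloride (Kumada); the silyl alcohol ⇒ 4-hydroxybenzyl alcohol + iPr3SiCl.
4. Rings: none is formed. All four benzene rings are bought intact; the phenyl ring is joined to the central ring in step 1 and the two outer rings in step 3.

**Route**

Step 1
Reactants: 1 1-bromo-3,5-dichlorobenzene; 2 (2-phenylethyl)magnesium chloride
Product: 3 1,3-dichloro-5-(2-phenylethyl)benzene
Conditions: 2 (1.15 equiv), Pd(dppf)Cl2·CH2Cl2 (2 mol%), THF, 0 °C → rt
Reagents that add atoms: none
Why: Kumada–Corriu coupling, in which Pd/dppf inserts only into the C–Br bond at room temperature (both C–Cl bonds stay as handles for step 3) and its wide bite angle lets reductive elimination of the primary alkyl group outrun β-hydride elimination; no stereocentre is formed.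

Step 2
Reactants: 4 4-(hydroxymethyl)phenol
Product: 6 [4-(triisopropylsilyloxy)phenyl]methanol, via sodium 4-(hydroxymethyl)phenolate 5 (not isolated)
Conditions: NaH (1.0 equiv), THF–DMF, 0 °C; then iPr3SiCl (1.0 equiv), 0 °C → rt
Reagents that add atoms: chlorotriisopropylsilane, CC(C)[Si](Cl)(C(C)C)C(C)C
Why: Chemoselective phenolate O-silylation, since one equivalent of NaH deprotonates only the phenol (pKa about 10 against about 15 for the benzylic OH) and the bulky triisopropylsilyl ether is stable to the carbonate/alkoxide of step 3 yet labile to fluoride; no stereocentre is formed.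

Step 3
Reactants: 3 1,3-dichloro-5-(2-phenylethyl)benzene; 6 [4-(triisopropylsilyloxy)phenyl]methanol
Product: 8 1-(2-phenylethyl)-3,5-bis{[4-(triisopropylsilyloxy)phenyl]methoxy}benzene, via mono-coupled aryl chloride 7 (not isolated)
Conditions: 6 (2.4 equiv), RockPhos Pd G3 (4 mol%), Cs2CO3 (3 equiv), toluene, 90 °C
Reagents that add atoms: none
Why: Double Buchwald–Hartwig-type Pd-catalysed C–O cross-coupling of an aryl chloride with a primary alcohol, where the bulky biarylphosphine speeds C–O reductive elimination ahead of β-hydride elimination, so both resorcinol C(aryl)–O bonds of the target are made here, each carrying its future benzyl group on oxygen; no stereocentre is formed.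

Step 4
Reactants: 8 1-(2-phenylethyl)-3,5-bis{[4-(triisopropylsilyloxy)phenyl]methoxy}benzene
Product: 11 4,6-bis(4-hydroxybenzyl)-5-(2-phenylethyl)benzene-1,3-diol (the target), via p-quinone methide 9 (not isolated), via mono-C-benzylated phenol 10 (not isolated)
Conditions: anhydrous CsF (2.5 equiv), DMF (0.05 M), 4 Å MS, Ar, rt → 70 °C; then 1 M HCl work-up
Reagents that add atoms: none
Why: Proposed new method: fluoride removes each silyl mask to give a para-phenoxide that expels the resorcinol aryloxide by 1,6-elimination, releasing p-quinone methide 9 beside an ambident aryloxide; recapture on oxygen only re-forms a cleavable ether, whereas recapture on carbon at C4/C6 (each ortho to one oxygen and para to the other) is made irreversible by rearomatisation, so the mixture funnels through 10 to the doubly C-benzylated tetraphenol and the masks are lost in the same operation; the closest known reaction types are the fluoride- or base-triggered 1,6-elimination of p-silyloxy- or p-hydroxybenzyl ethers (self-immolative linkers, alkaline cleavage of phenolic benzyl aryl ethers) and the 1,6-conjugate Friedel–Crafts-type addition of phenolates to p-quinone methides; no stereocentre is formed.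

**Compound list**
1 | 1-bromo-3,5-dichlorobenzene | Brc1cc(Cl)cc(Cl)c1 | starting material
2 | (2-phenylethyl)magnesium chloride (THF solution) | Cl[Mg]CCc1ccccc1 | starting material
3 | 1,3-dichloro-5-(2-phenylethyl)benzene | Clc1cc(Cl)cc(CCc2ccccc2)c1 | intermediate
4 | 4-(hydroxymethyl)phenol (4-hydroxybenzyl alcohol) | OCc1ccc(O)cc1 | starting material
5 | sodium 4-(hydroxymethyl)phenolate | [Na+].[O-]c1ccc(CO)cc1 | intermediate
6 | [4-(triisopropylsilyloxy)phenyl]methanol | OCc1ccc(O[Si](C(C)C)(C(C)C)C(C)C)cc1 | intermediate
7 | 1-chloro-3-(2-phenylethyl)-5-{[4-(triisopropylsilyloxy)phenyl]methoxy}benzene | Clc1cc(CCc2ccccc2)cc(OCc2ccc(O[Si](C(C)C)(C(C)C)C(C)C)cc2)c1 | intermediate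
8 | 1-(2-phenylethyl)-3,5-bis{[4-(triisopropylsilyloxy)phenyl]methoxy}benzene | CC(C)[Si](Oc1ccc(COc2cc(CCc3ccccc3)cc(OCc3ccc(O[Si](C(C)C)(C(C)C)C(C)C)cc3)c2)cc1)(C(C)C)C(C)C | intermediate
9 | 4-methylidenecyclohexa-2,5-dien-1-one (p-quinone methide) | C=C1C=CC(=O)C=C1 | intermediate
10 | 2-(4-hydroxybenzyl)-3-(2-phenylethyl)-5-{[4-(triisopropylsilyloxy)phenyl]methoxy}phenol (present as its caesium phenolate) | Oc1cc(OCc2ccc(O[Si](C(C)C)(C(C)C)C(C)C)cc2)cc(CCc2ccccc2)c1Cc1ccc(O)cc1 | intermediate
11 | 4,6-bis(4-hydroxybenzyl)-5-(2-phenylethyl)benzene-1,3-diol | Oc1ccc(Cc2c(O)cc(O)c(Cc3ccc(O)cc3)c2CCc2ccccc2)cc1 | target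

**Step count and risks**

Total step count: 4. Longest linear sequence: 3 steps (1 → 3 → 4, or equally 2 → 3 → 4).

The three steps most likely to fail:

Step 4 (the proposed new step). The free p-quinone methide may oligomerise, or be recaptured at C2 between the two oxygens, giving the 2,4-dibenzyl isomer. The fallback sets out from 8 and drops the anionic quinone-methide shuttle for a cationic migration with the silyl ethers left on. Catalytic TfOH (5 mol%) in HFIP–CH2Cl2 at 0 °C ionises each aryl benzyl ether and the 4-silyloxybenzyl cation is recaptured at ring carbon, the same acid-promoted O→C benzyl migration known for p-methoxybenzyl aryl ethers. This gives 4,6-bis{[4-(triisopropylsilyloxy)phenyl]methyl}-5-(2-phenylethyl)benzene-1,3-diol F1. A separate desilylation with TBAF/AcOH in THF at 0 °C then comes back to the route at 11.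

Step 3. The benzylic alkoxide on palladium may undergo β-hydride elimination, giving the aldehyde and hydrodechlorinated arene, or the second coupling may stall at 7. The fallback sets out from 3 and reverses the polarity of the ether synthesis. Pd-catalysed hydroxylation of both C–Cl bonds (tBuBrettPhos Pd G3, KOH, dioxane–H2O, 100 °C) gives 5-(2-phenylethyl)benzene-1,3-diol F2. A double Mitsunobu etherification of F2 with 6 (PPh3, DIAD, THF, 0 °C → rt) then comes back to the route at 8.

Step 1. The alkyl Grignard reagent may give β-hydride elimination or homocoupling products, or some coupling at C–Cl. The fallback sets out from 1 and builds the two-carbon link as an alkene first. Br-selective Suzuki–Miyaura coupling with (E)-2-phenylvinylboronic acid (Pd(PPh3)4, K2CO3, dioxane–H2O, 80 °C) gives (E)-1,3-dichloro-5-(2-phenylethenyl)benzene F3. Hydrogenation over 5% Pt/C (H2 1 atm, EtOAc, rt), which leaves the aryl chlorides intact, then comes back to the route at 3.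

**Further compounds**
F1 | step 4 | 4,6-bis{[4-(triisopropylsilyloxy)phenyl]methyl}-5-(2-phenylethyl)benzene-1,3-diol | CC(C)[Si](Oc1ccc(Cc2c(O)cc(O)c(Cc3ccc(O[Si](C(C)C)(C(C)C)C(C)C)cc3)c2CCc2ccccc2)cc1)(C(C)C)C(C)C
F2 | step 3 | 5-(2-phenylethyl)benzene-1,3-diol (dihydropinosylvin) | Oc1cc(O)cc(CCc2ccccc2)c1
F3 | step 1 | (E)-1,3-dichloro-5-(2-phenylethenyl)benzene | Clc1cc(Cl)cc(/C=C/c2ccccc2)c1
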